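**Plan**

- Cuts: (a) the two acyl–O bonds that tie the (R)-danshensu units to the C3 carboxyl and to the cinnamoyl carboxyl; (b) the Cα=Cβ bond of the C5 propenoate, back to a C5 aldehyde stored as a dimethyl acetal; (c) C3–C3a and O1–C7a of the furan ring.
- Enabling feature: C3 and O1 of the benzofuran are the nucleophilic α-carbon and the enol oxygen of a protocatechuoylacetate (C2 is its ketone carbon). C3a and C7a are neighbouring carbons of ring A (the benzo ring) that can carry iodine and bromine, with the bromine next to the C7 oxygen.
- Forward: ring A is bought and fitted with iodine, bromine, a MOM ether and the acetal. The furan ring (ring B), the only ring built, closes in a CuI domino C-/O-arylation. Aldehyde release, Knoevenagel–Doebner extension, double esterification and one acidolysis follow.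
- The β-keto ester is carried as its methyl ester, because an aroylacetate of an α-hydroxy ester would risk Lacey–Dieckmann closure to a tetronic acid and epimerisation in hot carbonate.
- Stereochemistry: both (R) centres are bought with natural danshensu and enter in step 14 by O-acylation, which leaves the C–O bond at the stereocentre untouched. No later step is basic.

Key step: step 9

Assumption: danshensu is used as the free acid; where only the sodium salt is at hand, acidification with dilute HCl and extraction into ethyl acetate delivers it.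

**Route**

Step 1
Reactants: 1 methyl 4-amino-3-hydroxybenzoate
Product: 2 methyl 4-amino-3-(methoxymethoxy)benzoate
Conditions: MOMCl, K2CO3, acetone, 0 °C → rt
Reagents that add atoms: chloromethyl methyl ether, COCCl
Why: Williamson-type O-alkylation: carbonate ionises only the phenol, whose phenoxide should outrun the aniline nitrogen that the para ester deactivates.

Step 2
Reactants: 2 methyl 4-amino-3-(methoxymethoxy)benzoate
Product: 3 methyl 4-amino-3-iodo-5-(methoxymethoxy)benzoate
Conditions: NIS, DMF, rt, dark
Reagents that add atoms: N-iodosuccinimide, O=C1CCC(=O)N1I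
Why: Electrophilic aromatic iodination: the attacked carbon is the only free position ortho to the amino group and is meta to the ester, so both directors agree, and the acid-free medium spares the MOM ether.

Step 3
Reactants: 3 methyl 4-amino-3-iodo-5-(methoxymethoxy)benzoate
Product: 5 methyl 4-bromo-3-iodo-5-(methoxymethoxy)benzoate, via arenediazonium bromide 4 (not isolated)
Conditions: t-BuONO, CuBr2, MeCN, 0 → 60 °C
Reagents that add atoms: copper dibromide, [Cu+2].[Br-].[Br-]; tert-butyl nitrite, CC(C)(C)ON=O (its nitrogen stays only in 4)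
Why: Sandmeyer bromination run with an alkyl nitrite in dry acetonitrile: diazotisation needs no mineral acid, CuBr2 hands bromine to the aryl radical born from 4, and the neutral medium should keep the MOM ether and the aryl iodide in place.

Step 4
Reactants: 5 methyl 4-bromo-3-iodo-5-(methoxymethoxy)benzoate
Product: 6 [4-bromo-3-iodo-5-(methoxymethoxy)phenyl]methanol
Conditions: i-Bu2AlH, CH2Cl2, −78 → 0 °C; aq. potassium sodium tartrate
Reagents that add atoms: none
Why: Hydride reduction of an aromatic ester with i-Bu2AlH, which at low temperature leaves aryl halides and the MOM acetal alone.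

Step 5
Reactants: 6 [4-bromo-3-iodo-5-(methoxymethoxy)phenyl]methanol
Product: 7 4-bromo-3-iodo-5-(methoxymethoxy)benzaldehyde
Conditions: MnO2 (activated), CH2Cl2, rt
Reagents that add atoms: none
Why: Heterogeneous MnO2 oxidation is selective for benzylic alcohols, stops at the aldehyde and is neutral.

Step 6
Reactants: 7 4-bromo-3-iodo-5-(methoxymethoxy)benzaldehyde
Product: 8 2-bromo-5-(dimethoxymethyl)-1-iodo-3-(methoxymethoxy)benzene
Conditions: HC(OMe)3, PPTS (cat.), MeOH, rt; Et3N
Reagents that add atoms: trimethyl orthoformate, COC(OC)OC; methanol, CO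
Why: Acid-catalysed acetalisation driven by the orthoester as water scavenger; PPTS at room temperature is too mild to solvolyse an aryl MOM ether, and the acetal hides the aldehyde from the enolate of step 9 (no Knoevenagel condensation).

Step 7
Reactants: 9 methyl 3,4-dihydroxybenzoate
Product: 10 methyl 2,2-dimethyl-1,3-benzodioxole-5-carboxylate
Conditions: Me2C(OMe)2, TsOH·H2O (cat.), PhMe, reflux (MeOH trapped on 4 Å sieves)
Reagents that add atoms: 2,2-dimethoxypropane, COC(C)(C)OC
Why: Acid-catalysed ketal exchange on a catechol, pulled to completion by removal of methanol; the ester is inert.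

Step 8
Reactants: 10 methyl 2,2-dimethyl-1,3-benzodioxole-5-carboxylate; 11 methyl acetate
Product: 12 methyl 3-(2,2-dimethyl-1,3-benzodioxol-5-yl)-3-oxopropanoate
Conditions: LiN(SiMe3)2, THF, −40 → 0 °C; cold 1 M HCl
Reagents that add atoms: none
Why: Crossed Claisen condensation: 10 cannot enolise, the lithium enolate of 11 is acylated at the ester carbonyl of 10, deprotonation of the β-keto ester drives the equilibrium, and the all-methyl ester set rules out alkoxide scrambling.

Step 9
Reactants: 12 methyl 3-(2,2-dimethyl-1,3-benzodioxol-5-yl)-3-oxopropanoate; 8 2-bromo-5-(dimethoxymethyl)-1-iodo-3-(methoxymethoxy)benzene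
Product: 14 methyl 5-(dimethoxymethyl)-2-(2,2-dimethyl-1,3-benzodioxol-5-yl)-7-(methoxymethoxy)-1-benzofuran-3-carboxylate, via alpha-aryl beta-keto ester 13 (not isolated)
Conditions: CuI (10 mol %), K2CO3 (dried), THF, 100 °C (sealed tube), Ar
Reagents that add atoms: none
Why: K2CO3 converts 12 into its potassium enolate, which chelates monovalent copper; oxidative addition of the C–I bond of 8 and reductive elimination from the trivalent copper aryl enolate forge C3–C3a (Hurtley-type C-arylation) and give 13. 13, more acidic than 12, is deprotonated at once, and its copper-bound ketone-enolate oxygen engages the neighbouring C–Br bond through a six-membered cupracycle whose reductive elimination forms O1–C7a (intramolecular Ullmann-type O-arylation). The furan ring (ring B) thus closes as a five-membered ring in a 5-exo mode with respect to the breaking C–Br bond, and aromatisation to the benzofuran makes the closure irreversible. The closest known reaction type is the CuI/K2CO3 domino coupling of 1-bromo-2-iodoarenes with β-keto esters to 2,3-disubstituted benzofurans, here applied to a more substituted pair. The step needs orientation control, secured by the halogen pattern of 8 (the weaker and less crowded C–I bond, flanked by H and Br, takes the intermolecular C-arylation, while the bromide between it and the MOM ether can only react intramolecularly, which places O1 next to the C7 oxygen), and it needs C- before O-arylation and ketone- rather than ester-oxygen closure, which follow from the soft copper enolate and the higher charge on the ketone oxygen. No stereocentre is formed or present, acetal, MOM ether and ketal are inert to carbonate, dry reagents hold back retro-Claisen cleavage of 13, and the plain methyl ester removes the Lacey–Dieckmann and epimerisation pathways that an ester of an α-hydroxy ester would open.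

Step 10
Reactants: 14 methyl 5-(dimethoxymethyl)-2-(2,2-dimethyl-1,3-benzodioxol-5-yl)-7-(methoxymethoxy)-1-benzofuran-3-carboxylate
Product: 16 2-(2,2-dimethyl-1,3-benzodioxol-5-yl)-5-formyl-7-(methoxymethoxy)-1-benzofuran-3-carboxylic acid, via potassium carboxylate acetal 15 (not isolated)
Conditions: KOH, THF–MeOH–H2O, 60 °C; then 1 M HCl to pH 2, THF–H2O, rt
Reagents that add atoms: potassium hydroxide, [K+].[OH-]; water, O
Why: Saponification of the hindered C3 ester meets only base-stable groups (acetal, MOM, ketal), and the brief acidification then hydrolyses the benzylic dimethyl acetal, by far the most acid-labile group, without touching the aryl MOM ether or the catechol ketal.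

Step 11
Reactants: 16 2-(2,2-dimethyl-1,3-benzodioxol-5-yl)-5-formyl-7-(methoxymethoxy)-1-benzofuran-3-carboxylic acid; 17 malonic acid
Product: 18 5-[(E)-2-carboxyethenyl]-2-(2,2-dimethyl-1,3-benzodioxol-5-yl)-7-(methoxymethoxy)-1-benzofuran-3-carboxylic acid
Conditions: pyridine, piperidine (cat.), 80 °C
Reagents that add atoms: none
Why: Knoevenagel–Doebner condensation: amine-catalysed addition of malonic acid is followed by decarboxylative elimination, which gives the (E)-cinnamic acid directly and needs no ester hydrolysis afterwards.

Step 12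
Reactants: 19 danshensu, (R)-3-(3,4-dihydroxyphenyl)-2-hydroxypropanoic acid
Product: 21 (R)-3-(2,2-dimethyl-1,3-benzodioxol-5-yl)-2-hydroxypropanoic acid, via bis-acetonide dioxolanone 20 (not isolated)
Conditions: Me2C(OMe)2, TsOH·H2O (cat.), acetone, rt; PhMe, reflux (4 Å sieves); then LiOH, THF–H2O, 0 °C; 1 M HCl to pH 3
Reagents that add atoms: 2,2-dimethoxypropane, COC(C)(C)OC; lithium hydroxide, [Li+].[OH-]
Why: Acid-catalysed ketal exchange first locks the α-hydroxy acid as its 1,3-dioxolan-4-one, which masks the carbinol oxygen while the catechol is ketalised on removal of methanol, and hydroxide then opens only this activated acyl ketal, the aryl ketal being inert to base and the (R) centre safe because no bond to it is broken.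

Step 13
Reactants: 21 (R)-3-(2,2-dimethyl-1,3-benzodioxol-5-yl)-2-hydroxypropanoic acid
Product: 22 tert-butyl (R)-3-(2,2-dimethyl-1,3-benzodioxol-5-yl)-2-hydroxypropanoate
Conditions: Cl3CC(=NH)Ot-Bu, CH2Cl2–cyclohexane, rt
Reagents that add atoms: tert-butyl 2,2,2-trichloroacetimidate, CC(C)(C)OC(=N)C(Cl)(Cl)Cl
Why: Imidate esterification: the carboxylic acid itself protonates the trichloroacetimidate and is tert-butylated, while the secondary alcohol, which would need a Lewis acid, and the ketal stay untouched, so the (R) centre is carried over unchanged.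

Step 14
Reactants: 18 5-[(E)-2-carboxyethenyl]-2-(2,2-dimethyl-1,3-benzodioxol-5-yl)-7-(methoxymethoxy)-1-benzofuran-3-carboxylic acid; 22 tert-butyl (R)-3-(2,2-dimethyl-1,3-benzodioxol-5-yl)-2-hydroxypropanoate (two equivalents)
Product: 24 protected schizotenuin A (diester of 18 in which each carboxyl is esterified by the carbinol oxygen of 22; both carbinol centres R; alkene E), via bis(acyl chloride) 23 (not isolated)
Conditions: Me2C=C(Cl)NMe2, CH2Cl2, 0 °C → rt; then 22, Et3N, DMAP (cat.), 0 °C → rt
Reagents that add atoms: 1-chloro-N,N,2-trimethylprop-1-en-1-amine, CC(C)=C(Cl)N(C)C (its chlorine stays only in 23)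
Why: Neutral acid chloride formation with an α-chloroenamine (no HCl, so MOM ether and ketals survive) followed by DMAP-catalysed O-acylation should overcome the hindrance and the vinylogous-carbonate deactivation of the C3 carboxyl; both (R) centres come from 22 and are retained because only the O–H bond of the carbinol reacts.

Step 15
Reactants: 24 protected schizotenuin A
Product: 25 schizotenuin A
Conditions: TFA–H2O (9:1), 0 °C → rt, Ar
Reagents that add atoms: none
Why: Global acidolysis: aqueous trifluoroacetic acid cleaves the tert-butyl esters by alkyl–oxygen fission and hydrolyses the three catechol ketals and the MOM ether, whereas the two secondary alkyl esters, the (E)-alkene and the stereocentres are stable to acid, water serving as trap for the cations released.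

**Compound list**

1 | methyl 4-amino-3-hydroxybenzoate | COC(=O)c1ccc(N)c(O)c1 | starting material
2 | methyl 4-amino-3-(methoxymethoxy)benzoate | COC(=O)c1ccc(N)c(OCOC)c1 | intermediate
3 | methyl 4-amino-3-iodo-5-(methoxymethoxy)benzoate | COC(=O)c1cc(I)c(N)c(OCOC)c1 | intermediate
4 | 2-iodo-4-(methoxycarbonyl)-6-(methoxymethoxy)benzenediazonium bromide (formed in the flask) | COC(=O)c1cc(I)c([N+]#N)c(OCOC)c1.[Br-] | intermediate
5 | methyl 4-bromo-3-iodo-5-(methoxymethoxy)benzoate | COC(=O)c1cc(I)c(Br)c(OCOC)c1 | intermediate
6 | [4-bromo-3-iodo-5-(methoxymethoxy)phenyl]methanol | OCc1cc(I)c(Br)c(OCOC)c1 | intermediate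
7 | 4-bromo-3-iodo-5-(methoxymethoxy)benzaldehyde | O=Cc1cc(I)c(Br)c(OCOC)c1 | intermediate
8 | 2-bromo-5-(dimethoxymethyl)-1-iodo-3-(methoxymethoxy)benzene | COC(OC)c1cc(I)c(Br)c(OCOC)c1 | intermediate
9 | methyl 3,4-dihydroxybenzoate | COC(=O)c1ccc(O)c(O)c1 | starting material
10 | methyl 2,2-dimethyl-1,3-benzodioxole-5-carboxylate | COC(=O)c1ccc2OC(C)(C)Oc2c1 | intermediate
11 | methyl acetate | COC(C)=O | starting material
12 | methyl 3-(2,2-dimethyl-1,3-benzodioxol-5-yl)-3-oxopropanoate | COC(=O)CC(=O)c1ccc2OC(C)(C)Oc2c1 | intermediate
13 | methyl 2-[2-bromo-5-(dimethoxymethyl)-3-(methoxymethoxy)phenyl]-3-(2,2-dimethyl-1,3-benzodioxol-5-yl)-3-oxopropanoate (formed in the flask; labile α-centre, present as its enolate) | COC(=O)C(C(=O)c1ccc2OC(C)(C)Oc2c1)c1cc(C(OC)OC)cc(OCOC)c1Br | intermediate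
14 | methyl 5-(dimethoxymethyl)-2-(2,2-dimethyl-1,3-benzodioxol-5-yl)-7-(methoxymethoxy)-1-benzofuran-3-carboxylate | COC(OC)c1cc(OCOC)c2oc(-c3ccc4OC(C)(C)Oc4c3)c(C(=O)OC)c2c1 | intermediate
15 | potassium 5-(dimethoxymethyl)-2-(2,2-dimethyl-1,3-benzodioxol-5-yl)-7-(methoxymethoxy)-1-benzofuran-3-carboxylate (formed in the flask) | COC(OC)c1cc(OCOC)c2oc(-c3ccc4OC(C)(C)Oc4c3)c(C(=O)[O-])c2c1.[K+] | intermediate
16 | 2-(2,2-dimethyl-1,3-benzodioxol-5-yl)-5-formyl-7-(methoxymethoxy)-1-benzofuran-3-carboxylic acid | O=Cc1cc(OCOC)c2oc(-c3ccc4OC(C)(C)Oc4c3)c(C(=O)O)c2c1 | intermediate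
17 | malonic acid | OC(=O)CC(=O)O | starting material
18 | 5-[(E)-2-carboxyethenyl]-2-(2,2-dimethyl-1,3-benzodioxol-5-yl)-7-(methoxymethoxy)-1-benzofuran-3-carboxylic acid | OC(=O)/C=C/c1cc(OCOC)c2oc(-c3ccc4OC(C)(C)Oc4c3)c(C(=O)O)c2c1 | intermediate
19 | danshensu, (R)-3-(3,4-dihydroxyphenyl)-2-hydroxypropanoic acid | O[C@H](Cc1ccc(O)c(O)c1)C(=O)O | starting material
20 | (R)-5-[(2,2-dimethyl-1,3-benzodioxol-5-yl)methyl]-2,2-dimethyl-1,3-dioxolan-4-one (formed in the flask) | CC1(C)O[C@H](Cc2ccc3OC(C)(C)Oc3c2)C(=O)O1 | intermediate
21 | (R)-3-(2,2-dimethyl-1,3-benzodioxol-5-yl)-2-hydroxypropanoic acid | O[C@H](Cc1ccc2OC(C)(C)Oc2c1)C(=O)O | intermediate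
22 | tert-butyl (R)-3-(2,2-dimethyl-1,3-benzodioxol-5-yl)-2-hydroxypropanoate | O[C@H](Cc1ccc2OC(C)(C)Oc2c1)C(=O)OC(C)(C)C | intermediate
23 | 5-[(E)-3-chloro-3-oxoprop-1-enyl]-2-(2,2-dimethyl-1,3-benzodioxol-5-yl)-7-(methoxymethoxy)-1-benzofuran-3-carbonyl chloride (formed in the flask) | O=C(Cl)/C=C/c1cc(OCOC)c2oc(-c3ccc4OC(C)(C)Oc4c3)c(C(=O)Cl)c2c1 | intermediate
24 | protected schizotenuin A: C7 MOM ether, three catechol acetonides, two tert-butyl esters; both carbinol centres R, alkene E | O=C(/C=C/c1cc(OCOC)c2oc(-c3ccc4OC(C)(C)Oc4c3)c(C(=O)O[C@H](Cc3ccc4OC(C)(C)Oc4c3)C(=O)OC(C)(C)C)c2c1)O[C@H](Cc1ccc2OC(C)(C)Oc2c1)C(=O)OC(C)(C)C | intermediate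
25 | schizotenuin A | O=C(/C=C/c1cc(O)c2oc(-c3ccc(O)c(O)c3)c(C(=O)O[C@H](Cc3ccc(O)c(O)c3)C(=O)O)c2c1)O[C@H](Cc1ccc(O)c(O)c1)C(=O)O | target

**Step count**

Total step count: 15.
Longest linear sequence: 11 steps (steps 1–6, 9–11, 14, 15, counted from 1).

**Steps most likely to fail**

Step 9 (key step).
- Risk: oxidative addition at the bromide, which sits between the new C3 substituent and the MOM ether, may be slow. The domino sequence would then halt halfway, and the waiting intermediate would lose its aroyl group by retro-Claisen cleavage.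
- Fallback: it sets out from 8 (with 10 as acyl donor) and comes back to the route at 14, splitting the domino into separately tunable palladium steps.
- The iodide of 8 is coupled chemoselectively with the Reformatsky reagent BrZnCH2CO2Me under Pd(PPh3)4 in THF (Negishi-type coupling). This gives methyl 2-[2-bromo-5-(dimethoxymethyl)-3-(methoxymethoxy)phenyl]acetate F1.
- Crossed Claisen acylation of its enolate (LiN(SiMe3)2, THF) with ester 10 gives 13, now isolated.
- An intramolecular enolate O-arylation catalysed by zerovalent palladium (Pd2(dba)3, DPEphos, Cs2CO3, toluene, 100 °C) closes O1–C7a to 14.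

Step 12.
- Risk: the acetone-derived oxocarbenium ion on the carbinol oxygen may be intercepted by the electron-rich ring (oxa-Pictet–Spengler closure), and ketal exchange at the catechol may stay incomplete.
- Fallback: it sets out from 19 and comes back to the route at 25, and it avoids any acid-catalysed ketalisation of danshensu.
- Neutral esterification of 19 with tert-butyl 2,2,2-trichloroacetimidate gives tert-butyl (R)-3-(3,4-dihydroxyphenyl)-2-hydroxypropanoate F2.
- Phenoxide alkylation (MOMCl, K2CO3, acetone) gives tert-butyl (R)-3-[3,4-bis(methoxymethoxy)phenyl]-2-hydroxypropanoate F3.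
- F3 takes the place of 22 under the conditions of step 14 (18 via 23) to give the tetra-MOM analogue of protected schizotenuin A F4.
- The acidolysis of step 15 then delivers 25.

Step 3.
- Risk: Lewis-acidic CuBr2 and the hydroxide equivalent formed on diazotisation may strip the MOM group before nitrogen has left, which would divert the material into diazo-oxide formation and decomposition.
- Fallback: it sets out from 3 and comes back to the route at 5, and it accepts the loss of the protecting group.
- A classical aqueous Sandmeyer reaction (NaNO2, 48 % aq. HBr, 0 °C; CuBr, 60 °C) cleaves the MOM ether on purpose. The strong acid keeps the ortho-hydroxy diazonium ion protonated until bromide has replaced nitrogen. This gives methyl 4-bromo-3-hydroxy-5-iodobenzoate F5.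
- F5 is protected again with MOMCl and K2CO3 in acetone to give 5.

**Further compounds**

F1 | step 9 | methyl 2-[2-bromo-5-(dimethoxymethyl)-3-(methoxymethoxy)phenyl]acetate | COC(=O)Cc1cc(C(OC)OC)cc(OCOC)c1Br
F2 | step 12 | tert-butyl (R)-3-(3,4-dihydroxyphenyl)-2-hydroxypropanoate | O[C@H](Cc1ccc(O)c(O)c1)C(=O)OC(C)(C)C
F3 | step 12 | tert-butyl (R)-3-[3,4-bis(methoxymethoxy)phenyl]-2-hydroxypropanoate | O[C@H](Cc1ccc(OCOC)c(OCOC)c1)C(=O)OC(C)(C)C
F4 | step 12 | tetra-MOM analogue of protected schizotenuin A | O=C(/C=C/c1cc(OCOC)c2oc(-c3ccc4OC(C)(C)Oc4c3)c(C(=O)O[C@H](Cc3ccc(OCOC)c(OCOC)c3)C(=O)OC(C)(C)C)c2c1)O[C@H](Cc1ccc(OCOC)c(OCOC)c1)C(=O)OC(C)(C)C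
F5 | step 3 | methyl 4-bromo-3-hydroxy-5-iodobenzoate | COC(=O)c1cc(I)c(Br)c(O)c1
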